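**Retrosynthetic overview**

1. Last bond: carbinol carbon C16 to the butenolide β-carbon. Both carbons are natively electrophilic (aldehyde carbon, β-carbon of an enoate), so 4-bromofuran-2(5H)-one is inverted into a nucleophilic β-acyl vinyl chromium reagent and added, under chiral-ligand control (sets 16R), to a lactol that masks the (Z)-hydroxy skipped enal.
2. The lactol comes from acid unmasking of a Z-trisubstituted allylic silyl ether carrying a dioxolane, made by Wittig olefination of an α-silyloxy ketone with a three-carbon acetal ylide (sets the olefin geometry).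
3. The α-silyloxy ketone comes from kinetic enolate hydroxylation of the Δ8(9) methyl ketone, itself from permanganate cleavage and thermodynamic dehydration of (−)-sclareol.
4. Rings: the trans-decalin (rings A and B, with the C5 and C10 stereocentres) is carried intact from sclareol. The butenolide ring is bought preformed. The only ring closed on the way is the six-membered lactol (step 5), which reacts in step 6 through its open-chain tautomer.

Assumption: (−)-sclareol, [2-(1,3-dioxolan-2-yl)ethyl]triphenylphosphonium bromide and 4-bromofuran-2(5H)-one are bought (the last is otherwise one step from tetronic acid); the chiral chromium ligand is prepared separately and recovered.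

Abbreviations: Dec = (4aS,8aS)-2,5,5,8a-tetramethyl-3,4,4a,5,6,7,8,8a-octahydronaphthalen-1-yl (the Δ8(9) bicycle, 5α-H, 10β-CH3). TBS = tert-butyldimethylsilyl. Side chain numbered from the decalin: C11, C12, C13 (bears CH2OH), C14 (=CH), C15, C16 (carbinol).

**Step 1**
Reactants: 1 (−)-sclareol, (13R)-labd-14-ene-8α,13-diol
Product: 2 8α-hydroxy-14,15-dinorlabdan-13-one
Conditions: KMnO4, MgSO4, acetone/H2O, 0 °C → rt
Reagents that add atoms: none
Why: Permanganate oxidative cleavage of the vinyl group and of the resulting α-hydroxy acid removes C14 and C15 and leaves the C13 methyl ketone, while the saturated decalin, the tertiary C8 alcohol and the C5/C10 stereocentres taken from sclareol are untouched.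

**Step 2**
Reactants: 2 8α-hydroxy-14,15-dinorlabdan-13-one
Product: 3 14,15-dinorlabd-8-en-13-one (4-Dec-butan-2-one)
Conditions: I2 (10 mol %), benzene, reflux (Dean–Stark)
Reagents that add atoms: none
Why: Acid-catalysed E1 dehydration (HI formed from I2) under thermodynamic control gives the tetrasubstituted C8=C9 olefin, the cyclic enol ether that the ketol can form being reopened under the same conditions because the unsaturated ketone is the thermodynamic sink; no new stereocentre.

**Step 3**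
Reactants: 3 14,15-dinorlabd-8-en-13-one
Product: 5 1-(TBS-oxy)-4-Dec-butan-2-one, via 1-hydroxy-4-Dec-butan-2-one 4 (not isolated)
Conditions: KN(SiMe3)2, THF, −78 °C; 2-(phenylsulfonyl)-3-phenyloxaziridine, −78 °C; then TBSCl, −78 → 0 °C
Reagents that add atoms: 2-(phenylsulfonyl)-3-phenyloxaziridine O=S(=O)(c1ccccc1)N1OC1c1ccccc1; tert-butyldimethylsilyl chloride CC(C)(C)[Si](C)(C)Cl
Why: The hindered amide deprotonates kinetically at the methyl group, Davis oxaziridine enolate hydroxylation delivers oxygen there, and the primary alkoxide is silylated in the same flask so the sensitive α-hydroxy ketone is never handled; the hindered tetrasubstituted alkene does not react with the oxaziridine.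

**Step 4**
Reactants: 5 1-(TBS-oxy)-4-Dec-butan-2-one; 6 [2-(1,3-dioxolan-2-yl)ethyl]triphenylphosphonium bromide
Product: 8 (2Z)-1-(TBS-oxy)-2-(2-Dec-ethyl)-4-(1,3-dioxolan-2-yl)but-2-ene, via phosphorus ylide 7 (not isolated)
Conditions: 6, KN(SiMe3)2, THF, −78 → 0 °C; then 5, −78 °C → rt
Reagents that add atoms: none
Why: Wittig olefination of an α-alkoxy ketone with a salt-free non-stabilised ylide (Still's Z-selective variant) places the CH2O group cis to the new chain, typically above 10:1, which is the C13=C14 geometry of the target.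

**Step 5**
Reactants: 8 (2Z)-1-(TBS-oxy)-2-(2-Dec-ethyl)-4-(1,3-dioxolan-2-yl)but-2-ene
Product: 10 5-(2-Dec-ethyl)-3,6-dihydro-2H-pyran-2-ol (anomer mixture), via hydroxy aldehyde 9 (not isolated)
Conditions: 1 M HCl, THF/H2O, 0 °C → rt; NaHCO3 quench
Reagents that add atoms: water O
Why: Acid hydrolysis removes the silyl ether and the dioxolane, and the Z geometry lets the freed hydroxy aldehyde close at once to the six-membered lactol, which protects the skipped enal from conjugation; the lactol carbon is an inconsequential anomeric mixture because the stereocentre at C16 is set only in step 6.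

**Step 6**
Reactants: 10 5-(2-Dec-ethyl)-3,6-dihydro-2H-pyran-2-ol; 11 4-bromofuran-2(5H)-one
Product: 13 4-[(1R,3Z)-1,5-dihydroxy-4-(2-Dec-ethyl)pent-3-en-1-yl]furan-2(5H)-one (target), via alkenylchromium 12 (not isolated)
Conditions: CrCl2 (4 equiv), chiral oxazoline–sulfonamide ligand (Kishi type, 4.4 equiv), Et3N, NiCl2(2,9-dimethyl-1,10-phenanthroline) (cat.), 11 (2 equiv), MeCN/THF, rt; neutral aqueous work-up
Reagents that add atoms: none
Why: Proposed new method: a ligand-controlled Nozaki–Hiyama–Kishi coupling in which zerovalent nickel (from NiCl2 and divalent chromium) inserts into the C–Br bond of the β-bromobutenolide, transmetalation to trivalent chromium gives a β-acyl alkenylchromium (a nucleophilic butenolide β-carbon), and this adds to the aldehyde carbon of the open-chain tautomer with which lactol 10 stands in ring–chain equilibrium (the hydroxy aldehyde already numbered 9 in step 5); the ligand antipode is the one that gives Si-face addition (16R) and must be assigned in a trial on 3-phenylpropanal; the closest known reactions are nickel/chromium couplings of β-iodoacrylates with aldehydes and Kishi's asymmetric nickel/chromium couplings of alkenyl halides with aliphatic aldehydes, and translactonisation of the product alkoxide is geometrically blocked because C16 is trans to the lactone carbonyl across the ring olefin.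

**Compound list**

1 | (−)-sclareol, (13R)-labd-14-ene-8α,13-diol | C=C[C@](C)(O)CC[C@@H]1[C@@]2(C)CCCC(C)(C)[C@@H]2CC[C@@]1(C)O | starting material
2 | 8α-hydroxy-14,15-dinorlabdan-13-one | CC(=O)CC[C@@H]1[C@@]2(C)CCCC(C)(C)[C@@H]2CC[C@@]1(C)O | intermediate
3 | 14,15-dinorlabd-8-en-13-one (4-Dec-butan-2-one) | CC1=C(CCC(C)=O)[C@@]2(C)CCCC(C)(C)[C@@H]2CC1 | intermediate
4 | 1-hydroxy-4-Dec-butan-2-one | CC1=C(CCC(=O)CO)[C@@]2(C)CCCC(C)(C)[C@@H]2CC1 | intermediate
5 | 1-(TBS-oxy)-4-Dec-butan-2-one | CC1=C(CCC(=O)CO[Si](C)(C)C(C)(C)C)[C@@]2(C)CCCC(C)(C)[C@@H]2CC1 | intermediate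
6 | [2-(1,3-dioxolan-2-yl)ethyl]triphenylphosphonium bromide | [Br-].C1COC(CC[P+](c2ccccc2)(c2ccccc2)c2ccccc2)O1 | starting material
7 | [2-(1,3-dioxolan-2-yl)ethylidene]triphenylphosphorane | C1COC(CC=P(c2ccccc2)(c2ccccc2)c2ccccc2)O1 | intermediate
8 | (2Z)-1-(TBS-oxy)-2-(2-Dec-ethyl)-4-(1,3-dioxolan-2-yl)but-2-ene | CC1=C(CC/C(=C/CC2OCCO2)CO[Si](C)(C)C(C)(C)C)[C@@]2(C)CCCC(C)(C)[C@@H]2CC1 | intermediate
9 | (3Z)-5-hydroxy-4-(2-Dec-ethyl)pent-3-enal | CC1=C(CC/C(=C/CC=O)CO)[C@@]2(C)CCCC(C)(C)[C@@H]2CC1 | intermediate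
10 | 5-(2-Dec-ethyl)-3,6-dihydro-2H-pyran-2-ol (anomer mixture) | CC1=C(CCC2=CCC(O)OC2)[C@@]2(C)CCCC(C)(C)[C@@H]2CC1 | intermediate
11 | 4-bromofuran-2(5H)-one | O=C1C=C(Br)CO1 | starting material
12 | 4-(dichlorochromio)furan-2(5H)-one (ligand-bound alkenylchromium) | O=C1C=C([Cr](Cl)Cl)CO1 | intermediate
13 | 4-[(1R,3Z)-1,5-dihydroxy-4-(2-Dec-ethyl)pent-3-en-1-yl]furan-2(5H)-one | CC1=C(CC/C(=C/C[C@@H](O)C2=CC(=O)OC2)CO)[C@@]2(C)CCCC(C)(C)[C@@H]2CC1 | target

**Totals**

Total step count: 6. Longest linear sequence: 6 steps (sclareol 1 to target 13). No protecting-group step remains after the key coupling.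

**Three steps most likely to fail, with fallbacks**

Step 6 (coupling on a lactol bearing a free hydroxyl; facial selectivity unproven). The fallback sets out from 8 and comes back at 13, and moves stereocontrol from the C–C bond formation to a ketone reduction. Chemoselective dioxolane cleavage of 8 (TESOTf, 2,4,6-collidine, CH2Cl2, 0 °C, then H2O) keeps the silyl ether and gives the open-chain aldehyde (3Z)-5-(TBS-oxy)-4-(2-Dec-ethyl)pent-3-enal F1. Ligand-free coupling of F1 with 11 through alkenylchromium 12 (CrCl2, NiCl2 cat., DMF, rt) gives the epimeric carbinol mixture 4-[(3Z)-1-hydroxy-5-(TBS-oxy)-4-(2-Dec-ethyl)pent-3-en-1-yl]furan-2(5H)-one F2. Dess–Martin oxidation gives the ketone 4-[(3Z)-5-(TBS-oxy)-4-(2-Dec-ethyl)pent-3-enoyl]furan-2(5H)-one F3, used at once because its C15 methylene is doubly activated. Corey–Bakshi–Shibata reduction with the (S)-methyl oxazaborolidine and catecholborane at −78 °C (butenolide as the large group) gives the (1R)-carbinol 4-[(1R,3Z)-1-hydroxy-5-(TBS-oxy)-4-(2-Dec-ethyl)pent-3-en-1-yl]furan-2(5H)-one F4. HF·pyridine in THF then gives 13.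

Step 4 (enolisable α-silyloxy ketone, functionalised ylide, Z selectivity needed). The fallback sets out from 5 and comes back at 10 (so it also bypasses step 5), and fixes the olefin geometry by a ring. Methylenation of 5 with Ph3P=CH2 gives 3-(TBS-oxy)-2-(2-Dec-ethyl)prop-1-ene F5. Bu4NF gives 2-(2-Dec-ethyl)prop-2-en-1-ol F6. Esterification with but-3-enoic acid (DCC, DMAP cat., 0 °C) gives 2-(2-Dec-ethyl)prop-2-en-1-yl but-3-enoate F7. Ring-closing metathesis with the second-generation Grubbs catalyst RuCl2(=CHPh)(PCy3)(H2IMes) in CH2Cl2 at 40 °C (benzoquinone additive; the tetrasubstituted C8=C9 olefin is inert) gives the lactone 5-(2-Dec-ethyl)-3,6-dihydro-2H-pyran-2-one F8. iBu2AlH at −78 °C reduces F8 to lactol 10.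

Step 2 (competing cyclic enol ether formation and Δ7/Δ8(17) isomers). The fallback sets out from 1 and comes back at 5; it moves the olefin equilibration to a stage with no ketone, but that stage is still an acid equilibration and needs isomer separation. Oxidation of 1 (RuCl3 cat., NaIO4, MeCN/H2O) gives (+)-sclareolide F9, which can also be bought. H2SO4 in MeOH opens and dehydrates it to methyl 2-Dec-acetate F10 (minor olefin isomers removed on AgNO3-impregnated silica). LiAlH4 gives 2-Dec-ethanol F11. I2, PPh3 and imidazole give 2-Dec-ethyl iodide F12. Iodine–lithium exchange (tBuLi, 2 equiv, Et2O, −78 °C) gives 2-Dec-ethyllithium F13, which is acylated with 2-(TBS-oxy)-N-methoxy-N-methylacetamide to give 5.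

**Further compounds**

F1 | step 6 | (3Z)-5-(TBS-oxy)-4-(2-Dec-ethyl)pent-3-enal | CC1=C(CC/C(=C/CC=O)CO[Si](C)(C)C(C)(C)C)[C@@]2(C)CCCC(C)(C)[C@@H]2CC1
F2 | step 6 | 4-[(3Z)-1-hydroxy-5-(TBS-oxy)-4-(2-Dec-ethyl)pent-3-en-1-yl]furan-2(5H)-one, both C1 epimers | CC1=C(CC/C(=C/CC(O)C2=CC(=O)OC2)CO[Si](C)(C)C(C)(C)C)[C@@]2(C)CCCC(C)(C)[C@@H]2CC1
F3 | step 6 | 4-[(3Z)-5-(TBS-oxy)-4-(2-Dec-ethyl)pent-3-enoyl]furan-2(5H)-one | CC1=C(CC/C(=C/CC(=O)C2=CC(=O)OC2)CO[Si](C)(C)C(C)(C)C)[C@@]2(C)CCCC(C)(C)[C@@H]2CC1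
F4 | step 6 | 4-[(1R,3Z)-1-hydroxy-5-(TBS-oxy)-4-(2-Dec-ethyl)pent-3-en-1-yl]furan-2(5H)-one | CC1=C(CC/C(=C/C[C@@H](O)C2=CC(=O)OC2)CO[Si](C)(C)C(C)(C)C)[C@@]2(C)CCCC(C)(C)[C@@H]2CC1
F5 | step 4 | 3-(TBS-oxy)-2-(2-Dec-ethyl)prop-1-ene | CC1=C(CCC(=C)CO[Si](C)(C)C(C)(C)C)[C@@]2(C)CCCC(C)(C)[C@@H]2CC1
F6 | step 4 | 2-(2-Dec-ethyl)prop-2-en-1-ol | CC1=C(CCC(=C)CO)[C@@]2(C)CCCC(C)(C)[C@@H]2CC1
F7 | step 4 | 2-(2-Dec-ethyl)prop-2-en-1-yl but-3-enoate | CC1=C(CCC(=C)COC(=O)CC=C)[C@@]2(C)CCCC(C)(C)[C@@H]2CC1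
F8 | step 4 | 5-(2-Dec-ethyl)-3,6-dihydro-2H-pyran-2-one | CC1=C(CCC2=CCC(=O)OC2)[C@@]2(C)CCCC(C)(C)[C@@H]2CC1
F9 | step 2 | (+)-sclareolide | O=C1C[C@@H]2[C@@]3(C)CCCC(C)(C)[C@@H]3CC[C@@]2(C)O1
F10 | step 2 | methyl 2-Dec-acetate | CC1=C(CC(=O)OC)[C@@]2(C)CCCC(C)(C)[C@@H]2CC1
F11 | step 2 | 2-Dec-ethanol | CC1=C(CCO)[C@@]2(C)CCCC(C)(C)[C@@H]2CC1
F12 | step 2 | 2-Dec-ethyl iodide | CC1=C(CCI)[C@@]2(C)CCCC(C)(C)[C@@H]2CC1
F13 | step 2 | 2-Dec-ethyllithium | CC1=C(CC[Li])[C@@]2(C)CCCC(C)(C)[C@@H]2CC1
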